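**Retrosynthetic overview**
- The anti-1,2-diol is made last from an (E)-trisubstituted olefin by asymmetric epoxidation, then hydrolysis with inversion at the tertiary carbon.
- The aryl ether comes from π-allyl etherification of 7-hydroxy-8-methoxycoumarin with an allylic acetate; the coumarin rings are bought intact.
- The butyrolactone, the only ring formed, comes from asymmetric hydrogenation and lactonisation of a γ-keto ester.
- Key step: the γ-keto ester is assembled in one operation from an allylic chloride, CO and a chiral ester homoenolate (β-zincio ester), which brings the methyl stereocentre with it.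

Assumption: the E-configured chloro acetate 2, 7-hydroxy-8-methoxycoumarin 7, both BINAP enantiomers and the L-series fructose-type epoxidation ketone are taken as catalogue items.

**Step 1**
Reactants: 1 methyl (2R)-3-bromo-2-methylpropanoate; 2 (2E)-4-chloro-3-methylbut-2-en-1-yl acetate
Product: 4 methyl (2S,6E)-8-acetoxy-2,6-dimethyl-4-oxooct-6-enoate, via zinc homoenolate 3 (not isolated)
Conditions: 1, Zn dust, LiCl, THF, 40 °C; supernatant added to 2, CO (1 atm), Pd(PPh3)4 (5 mol %), THF/DMA, 25 °C
Reagents that add atoms: carbon monoxide, [C-]#[O+]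
Why: Zinc insertion gives an ester homoenolate whose stereocentre is not the metalated carbon, zerovalent palladium ionises the allylic chloride much faster than the acetate, CO inserts at the unsubstituted π-allyl terminus, and the acylpalladium is captured by the homoenolate in a three-component carbonylative Negishi-type coupling, so the ester β-carbon is joined to an acyl carbon with the methyl stereocentre carried over from 1 (descriptor changes from R to S by priority only) and the E olefin kept through the syn π-allyl.

**Step 2**
Reactants: 4 methyl (2S,6E)-8-acetoxy-2,6-dimethyl-4-oxooct-6-enoate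
Product: 6 (2E)-3-methyl-4-[(2S,4S)-4-methyl-5-oxooxolan-2-yl]but-2-en-1-yl acetate, via hydroxy ester 5 (not isolated)
Conditions: H2 (50 atm), [RuCl(p-cymene)((R)-BINAP)]Cl (1 mol %), MeOH, 40 °C; then pyridinium p-toluenesulfonate (cat.), toluene, 60 °C
Reagents that add atoms: none
Why: Ester-directed Noyori asymmetric hydrogenation of a γ-keto ester sets the new (4S) carbinol under catalyst control (the ligand enantiomer that I recall, from memory, giving (R)-γ-valerolactone from levulinate esters, which is the same face here), leaves the trisubstituted olefin and the acetate alone, and acid then closes the cis-3,5-disubstituted γ-lactone.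

**Step 3**
Reactants: 6 (2E)-3-methyl-4-[(2S,4S)-4-methyl-5-oxooxolan-2-yl]but-2-en-1-yl acetate; 7 7-hydroxy-8-methoxy-2H-chromen-2-one
Product: 8 8-methoxy-7-{[(2E)-3-methyl-4-[(2S,4S)-4-methyl-5-oxooxolan-2-yl]but-2-en-1-yl]oxy}-2H-chromen-2-one
Conditions: Pd(PPh3)4 (5 mol %), K2CO3 (1.2 equiv), MeCN, 40 °C
Reagents that add atoms: none
Why: In this Tsuji–Trost O-allylation the phenoxide of 7 attacks the unsubstituted terminus of the π-allyl complex to give the linear ether (any branched tertiary ether re-ionises), the E geometry holds because syn/anti exchange would need a tertiary σ-allyl palladium, and no stereocentre is touched.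

**Step 4**
Reactants: 8 8-methoxy-7-{[(2E)-3-methyl-4-[(2S,4S)-4-methyl-5-oxooxolan-2-yl]but-2-en-1-yl]oxy}-2H-chromen-2-one
Product: 9 8-methoxy-7-{[(2S,3S)-3-methyl-3-{[(2S,4S)-4-methyl-5-oxooxolan-2-yl]methyl}oxiran-2-yl]methoxy}-2H-chromen-2-one
Conditions: Oxone (2KHSO5·KHSO4·K2SO4), 1,2:4,5-di-O-isopropylidene-β-L-erythro-2,3-hexodiulo-2,6-pyranose (30 mol %), K2CO3, Bu4NHSO4 (cat.), MeCN/dimethoxymethane–aq. Na2B4O7 buffer (pH 10.5), 0 °C
Reagents that add atoms: Oxone (active salt potassium peroxymonosulfate), [K+].[O-]S(=O)(=O)OO
Why: In this Shi asymmetric epoxidation the chiral dioxirane transfers oxygen through a spiro transition state to the electron-rich trisubstituted olefin only (the coumarin enoate is inert), and the L-series ketone gives the (2S,3S)-epoxide, the mirror image of the (R,R) sense of the D-fructose ketone.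

**Step 5**
Reactants: 9 8-methoxy-7-{[(2S,3S)-3-methyl-3-{[(2S,4S)-4-methyl-5-oxooxolan-2-yl]methyl}oxiran-2-yl]methoxy}-2H-chromen-2-one
Product: 10 7-{[(2S,3R)-2,3-dihydroxy-3-methyl-4-[(2S,4S)-4-methyl-5-oxooxolan-2-yl]butyl]oxy}-8-methoxy-2H-chromen-2-one
Conditions: HClO4 (5 mol %), THF/H2O (3:1), 0 °C to rt
Reagents that add atoms: water, O
Why: In this acid-catalysed epoxide hydrolysis of borderline SN2 type, water attacks the tertiary carbon with inversion (the secondary carbon is deactivated by the neighbouring aryloxymethyl group and keeps its C–O bond), so the (2S,3S)-epoxide gives the (2S,3R) anti-diol of the target.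

**Compound list**
1 | methyl (2R)-3-bromo-2-methylpropanoate | COC(=O)[C@@H](C)CBr | starting material
2 | (2E)-4-chloro-3-methylbut-2-en-1-yl acetate | CC(=O)OC/C=C(\C)CCl | starting material
3 | [(2R)-3-methoxy-2-methyl-3-oxopropyl]zinc bromide (zinc homoenolate) | COC(=O)[C@@H](C)C[Zn]Br | intermediate
4 | methyl (2S,6E)-8-acetoxy-2,6-dimethyl-4-oxooct-6-enoate | COC(=O)[C@@H](C)CC(=O)C/C(C)=C/COC(C)=O | intermediate
5 | methyl (2S,4S,6E)-8-acetoxy-4-hydroxy-2,6-dimethyloct-6-enoate (hydroxy ester) | COC(=O)[C@@H](C)C[C@H](O)C/C(C)=C/COC(C)=O | intermediate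
6 | (2E)-3-methyl-4-[(2S,4S)-4-methyl-5-oxooxolan-2-yl]but-2-en-1-yl acetate | CC(=O)OC/C=C(\C)C[C@@H]1C[C@H](C)C(=O)O1 | intermediate
7 | 7-hydroxy-8-methoxy-2H-chromen-2-one | COc1c(O)ccc2ccc(=O)oc12 | starting material
8 | 8-methoxy-7-{[(2E)-3-methyl-4-[(2S,4S)-4-methyl-5-oxooxolan-2-yl]but-2-en-1-yl]oxy}-2H-chromen-2-one | COc1c(OC/C=C(\C)C[C@@H]2C[C@H](C)C(=O)O2)ccc2ccc(=O)oc12 | intermediate
9 | 8-methoxy-7-{[(2S,3S)-3-methyl-3-{[(2S,4S)-4-methyl-5-oxooxolan-2-yl]methyl}oxiran-2-yl]methoxy}-2H-chromen-2-one | COc1c(OC[C@@H]3O[C@@]3(C)C[C@@H]2C[C@H](C)C(=O)O2)ccc2ccc(=O)oc12 | intermediate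
10 | 7-{[(2S,3R)-2,3-dihydroxy-3-methyl-4-[(2S,4S)-4-methyl-5-oxooxolan-2-yl]butyl]oxy}-8-methoxy-2H-chromen-2-one (CNP0300989.1) | COc1c(OC[C@H](O)[C@](C)(O)C[C@@H]2C[C@H](C)C(=O)O2)ccc2ccc(=O)oc12 | target

**Totals**
Total step count: 5. Longest linear sequence: 5 steps (1 and 2 to 10); 7 joins at step 3.

**Steps most likely to fail, with fallbacks**

Step 1 (three-component carbonylative coupling). The risks are direct allyl–alkyl coupling without CO, loss of olefin geometry, or attack on the acetate. The fallback separates carbonylation from C–C bond formation. It sets out from 2, which is thiocarbonylated (CO, EtSH, iPr2NEt, Pd(OAc)2/PPh3, THF) to the thioester S-ethyl (3E)-5-acetoxy-3-methylpent-3-enethioate F1. A Fukuyama coupling of this thioester with the zinc homoenolate 3 (PdCl2(PPh3)2, THF, rt) then gives the keto ester, and the route is rejoined at 4.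

Step 2 (asymmetric hydrogenation). The risks are a mismatch between catalyst and the existing methyl stereocentre, the wrong ligand sense (the (R)-BINAP assignment rests on the levulinate analogy and should be confirmed on a model), or migration of the β,γ-olefin into conjugation. The fallback sets out from 4 and reduces the ketone with an (S)-selective ketoreductase (NADPH recycled with isopropanol, pH 7 buffer, 30 °C). The enzyme tells the two methylene flanks apart without help from the ester and works under neutral conditions in which the olefin cannot migrate. The hydroxy ester 5 is lactonised as before and the route is rejoined at 6; no new compound arises (F0).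

Step 3 (palladium etherification). The risks are branched ether, E/Z erosion, or irreversible diene formation by β-hydride elimination from the reversibly formed π-allyl complex. The fallback abandons the π-allyl pathway. It sets out from 6, whose acetate is removed (K2CO3 cat., MeOH, 0 °C) to give the allylic alcohol (3S,5S)-5-[(2E)-4-hydroxy-2-methylbut-2-en-1-yl]-3-methyloxolan-2-one F2. This alcohol is coupled with 7 under Mitsunobu conditions (PPh3, DIAD, THF, 0 °C), an SN2 displacement at the primary carbon that cannot move the double bond, and the route is rejoined at 8.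

**Further compounds**
F1 | step 1 | S-ethyl (3E)-5-acetoxy-3-methylpent-3-enethioate | CCSC(=O)C/C(C)=C/COC(C)=O
F0 | step 2 | none | none
F2 | step 3 | (3S,5S)-5-[(2E)-4-hydroxy-2-methylbut-2-en-1-yl]-3-methyloxolan-2-one | OC/C=C(\C)C[C@@H]1C[C@H](C)C(=O)O1
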